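**Strategy.** The decalin is cut at C3–C4 of ring A (C1–C5, C10; labdane numbering). Ring B, the C10 methyl and the gem-dimethyl C4 are mapped onto (1S,5S)-(−)-verbenone: C8 is its carbonyl, C4 its cyclobutane CMe2. Conjugate allylation anti to that bridge presets the trans A/B fusion. The key step exploits gem-dimethyl C4 as a latent tertiary cation: SnCl4 cleaves the strained C7–C4 bond of the norpinanone and a (Z)-vinylsilane on C10 traps the cation, closing ring A while ring B is merely unveiled. The C8 ketone then gives C17 and the Δ7 alkene; Negishi carboalumination builds the side chain; a C16 + C16 ω-silyloxy acid is esterified at O15.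

Key step: step 4

Remark: the acyl group is read as 32-hydroxydotriacontanoyl (31 CH2 after C=O), commercial (1S)-(−)-verbenone is taken as enantiopure, and labdane numbering is used throughout (bicyclo[3.1.1]heptane C1/C2/C3/C4/C5/C6/C7 = labdane C7/C8/C9/C10/C5/C4/C6).

Step 1
Reactants: 1 (1S,5S)-(−)-verbenone
Product: 2 [(4-allyl-4,6,6-trimethylbicyclo[3.1.1]hept-2-en-2-yl)oxy]trimethylsilane (allyl on C4 anti to the CMe2 bridge)
Conditions: allylMgBr, CuBr·SMe2 (1 equiv), TMSCl, THF, −78 °C; Et3N, pentane, cold aq NaHCO3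
Reagents that add atoms: allylmagnesium bromide C=CC[Mg]Br; chlorotrimethylsilane C[Si](C)(C)Cl
Why: Organocopper conjugate addition accelerated by TMSCl should deliver the allyl group to the β,β-disubstituted enone from the face anti to the CMe2 bridge, which sets C10 with its methyl cis and its C1 chain trans to the future C4 substituent on C5 (the trans A/B fusion), and traps the C8–C9 enolate regiospecifically as the enol silane.

Step 2
Reactants: 2 [(4-allyl-4,6,6-trimethylbicyclo[3.1.1]hept-2-en-2-yl)oxy]trimethylsilane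
Product: 3 trimethyl({4,6,6-trimethyl-4-[(Z)-3-(triethylsilyl)prop-2-enyl]bicyclo[3.1.1]hept-2-en-2-yl}oxy)silane
Conditions: [Ir(OMe)(cod)]2 (cat.), 4,4′-di-tert-butyl-2,2′-bipyridine, Et3SiH, norbornene, THF, 40 °C
Reagents that add atoms: triethylsilane CC[SiH](CC)CC
Why: Iridium-catalysed dehydrogenative silylation of a terminal alkene with norbornene as hydrogen acceptor is a Z-selective route to vinylsilanes (Ir–Si insertion, then syn β-hydride elimination) and should leave the trisubstituted enol silane untouched.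

Step 3
Reactants: 3 trimethyl({4,6,6-trimethyl-4-[(Z)-3-(triethylsilyl)prop-2-enyl]bicyclo[3.1.1]hept-2-en-2-yl}oxy)silane
Product: 5 methyl 3-{4,6,6-trimethyl-2-oxo-4-[(Z)-3-(triethylsilyl)prop-2-enyl]bicyclo[3.1.1]heptan-3-yl}propanoate (C3 chain syn to the CMe2 bridge), via C9-epimeric Michael adduct 4 (not isolated)
Conditions: MeLi, THF, 0 °C; −78 °C, methyl acrylate (1.0 equiv, slow addition); LDA (1.3 equiv), −78 → −20 °C; AcOH, THF, −78 °C
Reagents that add atoms: methyl acrylate C=CC(=O)OC
Why: MeLi unmasks the regiodefined lithium enolate for Michael addition to the acrylate, and because C7 is a bridgehead C9 is the only enolisable ring position, so re-enolisation with LDA and kinetic protonation from the open face anti to the bridge should place the propanoate chain cis to the C10 methyl as the target requires at C9.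

Step 4
Reactants: 5 methyl 3-{4,6,6-trimethyl-2-oxo-4-[(Z)-3-(triethylsilyl)prop-2-enyl]bicyclo[3.1.1]heptan-3-yl}propanoate
Product: 7 methyl 3-[(1S,4aR,8aR)-5,5,8a-trimethyl-2-oxo-1,2,3,4,4a,5,8,8a-octahydronaphthalen-1-yl]propanoate, via trichlorostannyl enolate 6 (not isolated)
Conditions: SnCl4 (2.2 equiv), 2,6-di-tert-butyl-4-methylpyridine (0.3 equiv), CH2Cl2, −78 → 0 °C; sat. aq NaHCO3
Reagents that add atoms: none
Why: Proposed new method: SnCl4 binds the C8 carbonyl and the strained cyclobutane bond C7–C4 α to it heterolyses to a tin enolate (C7=C8) and the tertiary cation at C4, which the (Z)-vinylsilane on C10 attacks at its silicon-bearing carbon C3, after which chloride-assisted loss of the silyl group from the β-silyl cation at C2 leaves the C2=C3 alkene. The closest known reactions are the Lewis-acid opening of 4-substituted norpinanones with capture of the tertiary cation by a phenolic oxygen, and vinylsilane-terminated cation–olefin cyclisations; their combination with a carbon terminator on this ring system has not been shown. Ring A closes in a 6-endo-trig (ipso) mode, whereas ring B is not closed here but released from the bicycle. No new stereocentre is formed: the trans A/B fusion follows from the preset trans relation of the C1 chain on C10 and the C4 carbon on C5 (both equatorial on the half-chair of ring B), and C9 is untouched because the enolate forms towards C7. The step needs ring closure to beat proton loss from the C4 cation, protodesilylation and 5-exo attack; the β-silicon effect directs attack to C3, the chair-like six-membered transition state is favoured, and the hindered pyridine scavenges HCl.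

Step 5
Reactants: 7 methyl 3-[(1S,4aR,8aR)-5,5,8a-trimethyl-2-oxo-1,2,3,4,4a,5,8,8a-octahydronaphthalen-1-yl]propanoate
Product: 8 methyl 3-[(1S,4aR,8aR)-5,5,8a-trimethyl-2-oxodecahydronaphthalen-1-yl]propanoate
Conditions: H2 (1 atm), 10% Pd/C, EtOAc, rt
Reagents that add atoms: none
Why: Catalytic hydrogenation should saturate the only C=C bond (cis-disubstituted C2=C3) under neutral conditions that leave the ketone, the ester and the epimerisable C9 centre unchanged.

Step 6
Reactants: 8 methyl 3-[(1S,4aR,8aR)-5,5,8a-trimethyl-2-oxodecahydronaphthalen-1-yl]propanoate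
Product: 9 methyl 3-[(1S,4aR,8aR)-5,5,8a-trimethyl-2-(trifluoromethylsulfonyloxy)-1,4,4a,5,6,7,8,8a-octahydronaphthalen-1-yl]propanoate
Conditions: KHMDS (1.05 equiv), THF, −78 °C; PhNTf2, −78 → 0 °C
Reagents that add atoms: N-phenylbis(trifluoromethanesulfonimide) O=S(=O)(N(c1ccccc1)S(=O)(=O)C(F)(F)F)C(F)(F)F
Why: Kinetic deprotonation should occur at the unhindered C7 methylene and not at the tertiary C9–H next to the quaternary C10, so O-triflation of the enolate gives the Δ7 enol triflate and leaves C9 intact.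

Step 7
Reactants: 9 methyl 3-[(1S,4aR,8aR)-5,5,8a-trimethyl-2-(trifluoromethylsulfonyloxy)-1,4,4a,5,6,7,8,8a-octahydronaphthalen-1-yl]propanoate
Product: 10 methyl 3-[(1S,4aR,8aR)-2-(hydroxymethyl)-5,5,8a-trimethyl-1,4,4a,5,6,7,8,8a-octahydronaphthalen-1-yl]propanoate
Conditions: Bu3SnCH2OH, Pd(PPh3)4 (5 mol %), LiCl, 1,4-dioxane, 100 °C
Reagents that add atoms: (tributylstannyl)methanol CCCC[Sn](CCCC)(CCCC)CO
Why: Stille coupling of the enol triflate with the hydroxymethylstannane installs C17 at the alcohol oxidation level with the C7=C8 double bond fixed in place.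

Step 8
Reactants: 10 methyl 3-[(1S,4aR,8aR)-2-(hydroxymethyl)-5,5,8a-trimethyl-1,4,4a,5,6,7,8,8a-octahydronaphthalen-1-yl]propanoate
Product: 11 methyl 3-[(1S,4aR,8aR)-2-{[(tert-butyldimethylsilyl)oxy]methyl}-5,5,8a-trimethyl-1,4,4a,5,6,7,8,8a-octahydronaphthalen-1-yl]propanoate
Conditions: TBSCl, imidazole, DMF, rt
Reagents that add atoms: tert-butyldimethylsilyl chloride CC(C)(C)[Si](C)(C)Cl
Why: Silylation of the primary allylic alcohol masks O17 so that O15 can later be acylated alone.

Step 9
Reactants: 11 methyl 3-[(1S,4aR,8aR)-2-{[(tert-butyldimethylsilyl)oxy]methyl}-5,5,8a-trimethyl-1,4,4a,5,6,7,8,8a-octahydronaphthalen-1-yl]propanoate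
Product: 13 {[(1S,4aR,8aR)-1-(but-3-ynyl)-5,5,8a-trimethyl-1,4,4a,5,6,7,8,8a-octahydronaphthalen-2-yl]methoxy}(tert-butyl)dimethylsilane, via aldehyde 12 (not isolated)
Conditions: DIBAL-H (1.1 equiv), CH2Cl2, −78 °C; MeOH, K2CO3, dimethyl (1-diazo-2-oxopropyl)phosphonate, −78 °C → rt
Reagents that add atoms: dimethyl (1-diazo-2-oxopropyl)phosphonate CC(=O)C(=[N+]=[N-])P(=O)(OC)OC
Why: Half-reduction of the methyl ester (stable aluminium hemiacetal at −78 °C) followed in the same flask by Ohira–Bestmann homologation should give the terminal alkyne C13≡C14, and C9 is now allylic and no longer epimerisable by the base.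

Step 10
Reactants: 13 {[(1S,4aR,8aR)-1-(but-3-ynyl)-5,5,8a-trimethyl-1,4,4a,5,6,7,8,8a-octahydronaphthalen-2-yl]methoxy}(tert-butyl)dimethylsilane
Product: 14 ent-17-[(tert-butyldimethylsilyl)oxy]labda-7,13E-dien-15-ol
Conditions: Me3Al, Cp2ZrCl2 (0.25 equiv), CH2Cl2, 0 °C → rt; n-BuLi, THF, −78 °C; (CH2O)n, → rt
Reagents that add atoms: trimethylaluminium C[Al](C)C; paraformaldehyde (as formaldehyde) C=O
Why: Negishi zirconium-catalysed carboalumination adds methyl to C13 and aluminium to C14 in a syn fashion, and trapping the alanate with formaldehyde gives the allylic alcohol whose E geometry is fixed by that syn addition.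

Step 11
Reactants: 15 16-bromohexadecan-1-ol
Product: 16 [(16-bromohexadecyl)oxy](tert-butyl)dimethylsilane
Conditions: TBSCl, imidazole, DMF, rt
Reagents that add atoms: tert-butyldimethylsilyl chloride CC(C)(C)[Si](C)(C)Cl
Why: Silylation of the primary alcohol allows Grignard formation at the bromide end.

Step 12
Reactants: 16 [(16-bromohexadecyl)oxy](tert-butyl)dimethylsilane; 17 16-bromohexadecanoic acid
Product: 19 32-[(tert-butyldimethylsilyl)oxy]dotriacontanoic acid, via Grignard reagent 18 (not isolated)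
Conditions: 16: Mg, THF, 45 °C; 17: MeMgCl (1.0 equiv), THF, −20 °C; combined, Li2CuCl4 (3 mol %), −20 °C → rt; cold dilute aq HCl
Reagents that add atoms: none
Why: Copper-catalysed sp3–sp3 cross-coupling of a Grignard reagent with a primary alkyl bromide tolerates the magnesium carboxylate and joins the two C16 units into the C32 chain.

Step 13
Reactants: 14 ent-17-[(tert-butyldimethylsilyl)oxy]labda-7,13E-dien-15-ol; 19 32-[(tert-butyldimethylsilyl)oxy]dotriacontanoic acid
Product: 20 ent-17-[(tert-butyldimethylsilyl)oxy]labda-7,13E-dien-15-yl 32-[(tert-butyldimethylsilyl)oxy]dotriacontanoate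
Conditions: DIC, DMAP (cat.), CH2Cl2, rt
Reagents that add atoms: none
Why: Steglich esterification acylates the only free hydroxyl group, the primary allylic O15.

Step 14
Reactants: 20 ent-17-[(tert-butyldimethylsilyl)oxy]labda-7,13E-dien-15-yl 32-[(tert-butyldimethylsilyl)oxy]dotriacontanoate
Product: 21 ent-17-hydroxylabda-7,13E-dien-15-yl 32-hydroxydotriacontanoate (5R,9S,10R)
Conditions: HF·pyridine, pyridine/THF, 0 °C → rt
Reagents that add atoms: none
Why: Buffered HF should cleave both primary TBS ethers without acyl migration or attack on the allylic ester and the two trisubstituted alkenes.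

**Compound list**

1 | (1S,5S)-(−)-verbenone, (1S,5S)-4,6,6-trimethylbicyclo[3.1.1]hept-3-en-2-one | CC1=CC(=O)[C@H]2C[C@@H]1C2(C)C | starting material
2 | [(4-allyl-4,6,6-trimethylbicyclo[3.1.1]hept-2-en-2-yl)oxy]trimethylsilane, allyl on C4 (labdane C10) anti to the CMe2 bridge | C[C@]1(CC=C)C=C(O[Si](C)(C)C)[C@H]2C[C@@H]1C2(C)C | intermediate
3 | trimethyl({4,6,6-trimethyl-4-[(Z)-3-(triethylsilyl)prop-2-enyl]bicyclo[3.1.1]hept-2-en-2-yl}oxy)silane, same configuration as 2 | C[C@]1(C/C=C\[Si](CC)(CC)CC)C=C(O[Si](C)(C)C)[C@H]2C[C@@H]1C2(C)C | intermediate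
4 | C9 epimer of 5 (propanoate chain on bicyclic C3 anti to the CMe2 bridge), present as its lithium ester enolate | C[C@]1(C/C=C\[Si](CC)(CC)CC)[C@@H](CCC(=O)OC)C(=O)[C@H]2C[C@@H]1C2(C)C | intermediate (not isolated)
5 | methyl 3-{4,6,6-trimethyl-2-oxo-4-[(Z)-3-(triethylsilyl)prop-2-enyl]bicyclo[3.1.1]heptan-3-yl}propanoate, propanoate chain on C3 syn to the CMe2 bridge and cis to the C4 methyl | C[C@]1(C/C=C\[Si](CC)(CC)CC)[C@H](CCC(=O)OC)C(=O)[C@H]2C[C@@H]1C2(C)C | intermediate
6 | trichlorostannyl enolate (C7=C8) of 7 | COC(=O)CC[C@@H]1C(O[Sn](Cl)(Cl)Cl)=CC[C@@H]2C(C)(C)C=CC[C@@]12C | intermediate (not isolated)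
7 | methyl 3-[(1S,4aR,8aR)-5,5,8a-trimethyl-2-oxo-1,2,3,4,4a,5,8,8a-octahydronaphthalen-1-yl]propanoate (trans-fused, labdane Δ2) | COC(=O)CC[C@@H]1C(=O)CC[C@@H]2C(C)(C)C=CC[C@@]12C | intermediate
8 | methyl 3-[(1S,4aR,8aR)-5,5,8a-trimethyl-2-oxodecahydronaphthalen-1-yl]propanoate | COC(=O)CC[C@@H]1C(=O)CC[C@@H]2C(C)(C)CCC[C@@]12C | intermediate
9 | methyl 3-[(1S,4aR,8aR)-5,5,8a-trimethyl-2-(trifluoromethylsulfonyloxy)-1,4,4a,5,6,7,8,8a-octahydronaphthalen-1-yl]propanoate | COC(=O)CC[C@@H]1C(OS(=O)(=O)C(F)(F)F)=CC[C@@H]2C(C)(C)CCC[C@@]12C | intermediate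
10 | methyl 3-[(1S,4aR,8aR)-2-(hydroxymethyl)-5,5,8a-trimethyl-1,4,4a,5,6,7,8,8a-octahydronaphthalen-1-yl]propanoate | COC(=O)CC[C@@H]1C(CO)=CC[C@@H]2C(C)(C)CCC[C@@]12C | intermediate
11 | methyl 3-[(1S,4aR,8aR)-2-{[(tert-butyldimethylsilyl)oxy]methyl}-5,5,8a-trimethyl-1,4,4a,5,6,7,8,8a-octahydronaphthalen-1-yl]propanoate | COC(=O)CC[C@@H]1C(CO[Si](C)(C)C(C)(C)C)=CC[C@@H]2C(C)(C)CCC[C@@]12C | intermediate
12 | 3-[(1S,4aR,8aR)-2-{[(tert-butyldimethylsilyl)oxy]methyl}-5,5,8a-trimethyl-1,4,4a,5,6,7,8,8a-octahydronaphthalen-1-yl]propanal | O=CCC[C@@H]1C(CO[Si](C)(C)C(C)(C)C)=CC[C@@H]2C(C)(C)CCC[C@@]12C | intermediate (not isolated)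
13 | {[(1S,4aR,8aR)-1-(but-3-ynyl)-5,5,8a-trimethyl-1,4,4a,5,6,7,8,8a-octahydronaphthalen-2-yl]methoxy}(tert-butyl)dimethylsilane | C#CCC[C@@H]1C(CO[Si](C)(C)C(C)(C)C)=CC[C@@H]2C(C)(C)CCC[C@@]12C | intermediate
14 | ent-17-[(tert-butyldimethylsilyl)oxy]labda-7,13E-dien-15-ol (5R,9S,10R) | C/C(=C\CO)CC[C@@H]1C(CO[Si](C)(C)C(C)(C)C)=CC[C@@H]2C(C)(C)CCC[C@@]12C | intermediate
15 | 16-bromohexadecan-1-ol | OCCCCCCCCCCCCCCCCBr | starting material
16 | [(16-bromohexadecyl)oxy](tert-butyl)dimethylsilane | CC(C)(C)[Si](C)(C)OCCCCCCCCCCCCCCCCBr | intermediate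
17 | 16-bromohexadecanoic acid | OC(=O)CCCCCCCCCCCCCCCBr | starting material
18 | {16-[(tert-butyldimethylsilyl)oxy]hexadecyl}magnesium bromide | CC(C)(C)[Si](C)(C)OCCCCCCCCCCCCCCCC[Mg]Br | intermediate (not isolated)
19 | 32-[(tert-butyldimethylsilyl)oxy]dotriacontanoic acid | OC(=O)CCCCCCCCCCCCCCCCCCCCCCCCCCCCCCCO[Si](C)(C)C(C)(C)C | intermediate
20 | ent-17-[(tert-butyldimethylsilyl)oxy]labda-7,13E-dien-15-yl 32-[(tert-butyldimethylsilyl)oxy]dotriacontanoate | C/C(=C\COC(=O)CCCCCCCCCCCCCCCCCCCCCCCCCCCCCCCO[Si](C)(C)C(C)(C)C)CC[C@@H]1C(CO[Si](C)(C)C(C)(C)C)=CC[C@@H]2C(C)(C)CCC[C@@]12C | intermediate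
21 | ent-17-hydroxylabda-7,13E-dien-15-yl 32-hydroxydotriacontanoate (5R,9S,10R) | C/C(=C\COC(=O)CCCCCCCCCCCCCCCCCCCCCCCCCCCCCCCO)CC[C@@H]1C(CO)=CC[C@@H]2C(C)(C)CCC[C@@]12C | target

**Step count.** Total: 14 steps. Longest linear sequence: 12 steps (1–10, 13, 14).

**Steps most likely to fail**

Step 4 (Proposed new method). The C4 cation may lose a proton or suffer a hydride shift from C5, or the vinylsilane may be protodesilylated, faster than the 6-endo ring closure. The fallback closes ring A by metathesis with known reactions; it sets out from 1 and comes back at 8. Copper-mediated conjugate addition of vinylmagnesium bromide with TMSCl would give the 4-vinyl enol silane F1. The sequence of step 3 (MeLi, methyl acrylate, LDA, kinetic protonation) would give the vinyl keto ester F2. Iodotrimethylsilane (TMSCl/NaI, MeCN, 0 °C, then water) would open the cyclobutane to the tertiary iodide F3. Keck radical allylation (allyltributylstannane, AIBN, benzene, 80 °C) would give the 1,7-diene F4, and ring-closing metathesis (Grubbs II, CH2Cl2, 40 °C) would close ring A as the Δ1-octalone F5. Hydrogenation (H2, Pd/C) would then give 8.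

Step 3. The acrylate may be oligomerised by the ester enolate, re-enolisation of the hindered C9–H may stay incomplete, or the protonation may show poor facial selectivity; each erodes the C9 configuration. The fallback builds the chain so that the C9–H is delivered to a discrete enol silane; it sets out from 3 and comes back at 5. MeLi followed by Eschenmoser's salt would give the Mannich base F6, and quaternisation (MeI) with elimination (NaHCO3) the exocyclic enone F7. A fluoride-catalysed Mukaiyama–Michael addition of 1-methoxy-1-(trimethylsilyloxy)ethene would add C12–C13 and give the enol silane F8. Its protonation (Bu4NF, AcOH, THF, −78 °C) from the face anti to the bridge would give 5.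

Step 2. The allyl group may be hydrosilylated or isomerised, and unselective β-hydride elimination may give the E-vinylsilane or an allylsilane. The fallback brings in the three carbons as an alkyne; it sets out from 1 and comes back at 3. TiCl4-promoted conjugate propargylation with allenyltributylstannane (CH2Cl2, −78 °C) would give the propargyl ketone F9. Ruthenium-catalysed trans-hydrosilylation ([RuCl2(p-cymene)]2, Et3SiH, CH2Cl2) would give the (Z)-vinylsilane ketone F10, and LDA followed by TMSCl would give 3.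

**Further compounds**

F1 | step 4 | trimethyl[(4,6,6-trimethyl-4-vinylbicyclo[3.1.1]hept-2-en-2-yl)oxy]silane, vinyl anti to the CMe2 bridge | C[C@]1(C=C)C=C(O[Si](C)(C)C)[C@H]2C[C@@H]1C2(C)C
F2 | step 4 | methyl 3-(4,6,6-trimethyl-2-oxo-4-vinylbicyclo[3.1.1]heptan-3-yl)propanoate, chain syn to the bridge | C[C@]1(C=C)[C@H](CCC(=O)OC)C(=O)[C@H]2C[C@@H]1C2(C)C
F3 | step 4 | methyl 3-[4-(2-iodopropan-2-yl)-3-methyl-6-oxo-3-vinylcyclohexyl]propanoate, tertiary iodide with labdane 5S,9S,10S configuration | COC(=O)CC[C@@H]1C(=O)CC[C@H](C(C)(C)I)[C@@]1(C)C=C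
F4 | step 4 | methyl 3-[3-methyl-4-(2-methylpent-4-en-2-yl)-6-oxo-3-vinylcyclohexyl]propanoate | COC(=O)CC[C@@H]1C(=O)CC[C@H](C(C)(C)CC=C)[C@@]1(C)C=C
F5 | step 4 | methyl 3-[(1S,4aR,8aR)-5,5,8a-trimethyl-2-oxo-1,2,3,4,4a,5,6,8a-octahydronaphthalen-1-yl]propanoate (labdane Δ1) | COC(=O)CC[C@@H]1C(=O)CC[C@@H]2C(C)(C)CC=C[C@@]12C
F6 | step 3 | 3-[(dimethylamino)methyl]-4,6,6-trimethyl-4-[(Z)-3-(triethylsilyl)prop-2-enyl]bicyclo[3.1.1]heptan-2-one | C[C@]1(C/C=C\[Si](CC)(CC)CC)[C@@H](CN(C)C)C(=O)[C@H]2C[C@@H]1C2(C)C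
F7 | step 3 | 4,6,6-trimethyl-3-methylidene-4-[(Z)-3-(triethylsilyl)prop-2-enyl]bicyclo[3.1.1]heptan-2-one | C[C@]1(C/C=C\[Si](CC)(CC)CC)C(=C)C(=O)[C@H]2C[C@@H]1C2(C)C
F8 | step 3 | methyl 3-{4,6,6-trimethyl-4-[(Z)-3-(triethylsilyl)prop-2-enyl]-2-(trimethylsilyloxy)bicyclo[3.1.1]hept-2-en-3-yl}propanoate | C[C@]1(C/C=C\[Si](CC)(CC)CC)C(CCC(=O)OC)=C(O[Si](C)(C)C)[C@H]2C[C@@H]1C2(C)C
F9 | step 2 | 4,6,6-trimethyl-4-(prop-2-ynyl)bicyclo[3.1.1]heptan-2-one, propargyl anti to the CMe2 bridge | C[C@]1(CC#C)CC(=O)[C@H]2C[C@@H]1C2(C)C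
F10 | step 2 | 4,6,6-trimethyl-4-[(Z)-3-(triethylsilyl)prop-2-enyl]bicyclo[3.1.1]heptan-2-one | C[C@]1(C/C=C\[Si](CC)(CC)CC)CC(=O)[C@H]2C[C@@H]1C2(C)C
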